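**Retrosynthetic overview**
1. Feature used (labdane numbering): C5 carries the gem-dimethyl carbon C4, and ring B (C5–C10) needs an oxygen at C8 to place the 7-ene. A pinane ketone in which C4 is also bonded to C7 (a cyclobutane bond α to a C8 carbonyl) is this pattern in masked form.
2. Target ⇐ acetonide removal, C8 methyl by coupling of the C7 enol triflate, and α-face dihydroxylation of C2=C3, all from a trans-decal-2-en-8-one that already carries the side chain.
3. That decalenone ⇐ pinanone Z-vinylsilane: a Lewis acid breaks C4–C7 and the C4 cation is captured at C3, which forms C3–C4 and closes ring A; C9 is then equilibrated. Ring B is the six-membered ring inherited from verbenone, so ring B comes first and ring A second.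
4. Pinanone vinylsilane ⇐ (+)-verbenone: vinyl conjugate addition anti to the bridge (C10), C9 alkylation with the C11–C16 iodide, then vinyl → aldehyde → alkyne → Z-vinylsilane.
5. C11–C16 iodide ⇐ methyl hydrogen (R)-3-methylglutarate by ester reduction, lactonisation and iodide opening of the lactone.

Key step: step 9

Remark: labdane numbering is used for every intermediate from verbenone onward; the C9 configuration drawn for compounds 10–17 (side chain anti to the gem-dimethyl bridge) is the expected one but is immaterial, because step 9 resets this centre.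

**Route**

Step 1
Reactants: 1 methyl hydrogen (R)-3-methylglutarate
Product: 3 (S)-4-methyloxan-2-one, via (S)-5-hydroxy-3-methylpentanoic acid 2 (not isolated)
Conditions: LiBH4 (2.5 equiv), THF, 0 °C → reflux; then 3 M HCl, rt
Reagents that add atoms: none
Why: Chemoselective LiBH4 reduction of the ester in the presence of the lithium carboxylate, followed by acid lactonisation, turns the ester terminus into the future C11 without touching the C13 stereocentre.

Step 2
Reactants: 3 (S)-4-methyloxan-2-one
Product: 5 methyl (R)-5-iodo-3-methylpentanoate, via trimethylsilyl (R)-5-iodo-3-methylpentanoate 4 (not isolated)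
Conditions: Me3SiI, CH2Cl2, 0 °C → rt; then MeOH, rt
Reagents that add atoms: iodotrimethylsilane C[Si](C)(C)I; methanol CO
Why: Silyl activation of the lactone carbonyl and SN2 attack of iodide at O–CH2 (iodotrimethylsilane lactone opening) give the ω-iodo silyl ester, which methanol and the HI formed in the flask convert into the methyl ester (Fischer esterification), the stereocentre being remote from both events.

Step 3
Reactants: 6 (1R,5R)-(+)-verbenone; 7 vinylmagnesium bromide
Product: 8 (1R,4S,5S)-4-ethenyl-4,6,6-trimethylbicyclo[3.1.1]heptan-2-one (vinyl anti to the CMe2 bridge)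
Conditions: CuBr·SMe2 (10 mol%), THF, −40 → 0 °C; aq. NH4Cl
Reagents that add atoms: none
Why: Copper-catalysed conjugate addition of the Grignard reagent to the β,β-disubstituted enone should deliver vinyl to the face anti to the gem-dimethyl bridge, which sets the quaternary centre (future C10) with the vinyl group (future C1–C2) trans to the bridge carbon (future C4).

Step 4
Reactants: 8 (1R,4S,5S)-4-ethenyl-4,6,6-trimethylbicyclo[3.1.1]heptan-2-one; 5 methyl (R)-5-iodo-3-methylpentanoate
Product: 10 methyl (3S)-5-(4-ethenyl-4,6,6-trimethyl-2-oxobicyclo[3.1.1]hept-3-yl)-3-methylpentanoate (chain at C9 anti to the CMe2 bridge), via lithium enolate 9 (not isolated)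
Conditions: LiN(i-Pr)2, THF, −78 °C; then 5, DMPU, −78 → 0 °C
Reagents that add atoms: none
Why: The ketone can enolise only towards C9, because the bridgehead C7–H cannot give a bridgehead enolate (Bredt's rule), so one lithium enolate forms and its SN2 alkylation by the primary iodide should occur anti to the gem-dimethyl bridge.

Step 5
Reactants: 10 alkylated vinyl ketone
Product: 12 methyl (3S)-5-[4-(2-hydroxyethyl)-4,6,6-trimethyl-2-oxobicyclo[3.1.1]hept-3-yl]-3-methylpentanoate, via B-alkyl-9-BBN adduct 11 (not isolated)
Conditions: 9-BBN, THF, 0 °C → rt; then NaBO3·4H2O, H2O, rt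
Reagents that add atoms: sodium perborate [Na+].[Na+].O[B-]1(O)OO[B-](O)(O)OO1
Why: Hydroboration–oxidation: 9-BBN adds anti-Markovnikov to the terminal vinyl group much faster than it reduces the hindered ketone or the ester, and perborate oxidises the C–B bond without saponifying the methyl ester.

Step 6
Reactants: 12 primary alcohol
Product: 13 methyl (3S)-3-methyl-5-[4,6,6-trimethyl-2-oxo-4-(2-oxoethyl)bicyclo[3.1.1]hept-3-yl]pentanoate
Conditions: Dess–Martin periodinane (2.5 equiv), NaHCO3, CH2Cl2, 0 °C → rt
Reagents that add atoms: none
Why: Dess–Martin oxidation takes the primary alcohol (any hemiketal with the C8 carbonyl being in equilibrium with the open form) to the aldehyde C2 under buffered conditions that leave ketone and ester alone, and the excess oxidant would also return to the ketone any C8 carbinol formed by over-reduction in step 5.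

Step 7
Reactants: 13 aldehyde
Product: 14 methyl (3S)-3-methyl-5-[4,6,6-trimethyl-2-oxo-4-(prop-2-ynyl)bicyclo[3.1.1]hept-3-yl]pentanoate
Conditions: MeC(O)C(N2)P(O)(OMe)2, K2CO3, MeOH, 0 °C → rt
Reagents that add atoms: dimethyl (1-diazo-2-oxopropyl)phosphonate CC(=O)C(=[N+]=[N-])P(=O)(OC)OC
Why: Seyferth–Gilbert homologation with the Ohira–Bestmann reagent converts the unhindered aldehyde into the terminal alkyne (adding C3) under K2CO3/MeOH, in which the hindered ketone is inert and methanolysis of the methyl ester is degenerate.

Step 8
Reactants: 14 terminal alkyne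
Product: 15 methyl (3S)-5-{4-[(Z)-3-(dimethylphenylsilyl)prop-2-enyl]-4,6,6-trimethyl-2-oxobicyclo[3.1.1]hept-3-yl}-3-methylpentanoate
Conditions: PhMe2SiH, [RuCl2(p-cymene)]2 (2.5 mol%), CH2Cl2, 40 °C
Reagents that add atoms: dimethylphenylsilane C[SiH](C)c1ccccc1
Why: Ruthenium-catalysed trans-hydrosilylation of a terminal alkyne places silicon on the terminal carbon and should give the (Z)-β-vinylsilane without strong base, so ketone and ester are untouched.

Step 9
Reactants: 15 pinanone Z-vinylsilane
Product: 18 methyl (13S)-8-oxo-17-norlabd-2-en-15-oate (trans-fused; 9α-H), via cyclised trichlorotin enolate 16 (not isolated), via 9-epi ketone 17 (not isolated)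
Conditions: SnCl4 (2.5 equiv), CH2Cl2, −78 → 0 °C; then NaOMe, MeOH, 0 °C → rt
Reagents that add atoms: none
Why: Proposed new method: SnCl4 on the C8 carbonyl should let the strained C4–C7 bond, which overlaps with the carbonyl π system, ionise in a retro-aldol sense to a C7–C8 tin enolate and a tertiary C4 cation, which the Z-vinylsilane attacks through its silicon-bearing carbon C3, the β-silyl cation at C2 then losing silicon to chloride to leave the C2–C3 alkene. The closest known reaction types are the Lewis-acid scission of pinane ketones to p-menthane cations trapped by halide, acetate or phenol oxygen, and vinylsilane-terminated cation cyclisations; joining them in one operation is the new part. Ring A closes in a 6-endo-trig mode with ipso substitution at silicon, the only mode that puts the cation β to silicon, and the Z geometry is needed so that the new C3–C4 bond and the C1 arm end up cis across the ring alkene. The trans ring fusion is not created here; it follows from the trans relation of C4 on C5 and the C1 arm on C10 fixed in step 3, and neither centre is touched. The one stereocentre set is C9: methoxide equilibrates it through the C8 enolate to the epimer with the side chain equatorial (9α-H), while C7 ceases to be stereogenic. The step needs cation capture to outrun proton loss and 1,2-hydride shift from C5, which the intramolecular six-membered approach of an electron-rich vinylsilane at low temperature should secure.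

Step 10
Reactants: 18 decalenone
Product: 19 methyl (13S)-2α,3α-dihydroxy-8-oxo-17-norlabdan-15-oate
Conditions: OsO4 (5 mol%), NMO, acetone/H2O (4:1), rt
Reagents that add atoms: osmium tetroxide O=[Os](=O)(=O)=O; N-methylmorpholine N-oxide C[N+]1([O-])CCOCC1; water O
Why: Catalytic OsO4/NMO syn-dihydroxylation should take place on the α face of C2=C3, because the β face is shielded by the axial C10 and 4β methyl groups, which sets C2 and C3 as the 2α,3α-cis-diol.

Step 11
Reactants: 19 keto diol
Product: 20 methyl (13S)-2α,3α-(isopropylidenedioxy)-8-oxo-17-norlabdan-15-oate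
Conditions: Me2C(OMe)2, PPTS (cat.), acetone, rt
Reagents that add atoms: 2,2-dimethoxypropane COC(C)(C)OC
Why: Acid-catalysed transketalisation of the cis-1,2-diol gives the five-membered acetonide, which masks both hydroxyl groups against base and triflating agent.

Step 12
Reactants: 20 keto acetonide
Product: 22 methyl (13S)-2α,3α-(isopropylidenedioxy)-8-(trifluoromethanesulfonyloxy)-17-norlabd-7-en-15-oate, via potassium C7–C8 enolate 21 (not isolated)
Conditions: KN(SiMe3)2 (1.1 equiv), THF, −78 °C; then PhNTf2, −78 → 0 °C
Reagents that add atoms: N-phenylbis(trifluoromethanesulfonimide) O=S(=O)(N(c1ccccc1)S(=O)(=O)C(F)(F)F)C(F)(F)F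
Why: Kinetic enolisation with the hindered amide base should remove a C7 proton of the ketone in preference to the neopentyl C9–H or the less acidic ester α-protons, and O-triflation of this enolate fixes the double bond at C7–C8.

Step 13
Reactants: 22 enol triflate
Product: 23 methyl (13S)-2α,3α-(isopropylidenedioxy)labd-7-en-15-oate
Conditions: Me2CuLi (MeLi, CuI), THF, −20 → 0 °C
Reagents that add atoms: lithium dimethylcuprate [Li+].C[Cu-]C
Why: Cuprate cross-coupling of the enol triflate replaces OTf by methyl (C17) with the alkene held at C7–C8, the ester and acetonide being inert to the cuprate at low temperature.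

Step 14
Reactants: 23 acetonide
Product: 24 methyl (13S)-2α,3α-dihydroxylabd-7-en-15-oate (target CNP0574074.1)
Conditions: AcOH/H2O (4:1), 40 °C
Reagents that add atoms: none
Why: Mild aqueous acid hydrolysis of the acetonide should release the diol without moving the trisubstituted alkene or hydrolysing the methyl ester.

**Compound list**
1 | methyl hydrogen (R)-3-methylglutarate | COC(=O)C[C@H](C)CC(=O)O | starting material
2 | (S)-5-hydroxy-3-methylpentanoic acid (not isolated) | OC(=O)C[C@@H](C)CCO | intermediate
3 | (S)-4-methyloxan-2-one | O=C1C[C@@H](C)CCO1 | intermediate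
4 | trimethylsilyl (R)-5-iodo-3-methylpentanoate (not isolated) | C[Si](C)(C)OC(=O)C[C@@H](C)CCI | intermediate
5 | methyl (R)-5-iodo-3-methylpentanoate | COC(=O)C[C@@H](C)CCI | intermediate
6 | (1R,5R)-(+)-verbenone | CC1=CC(=O)[C@@H]2C[C@H]1C2(C)C | starting material
7 | vinylmagnesium bromide | C=C[Mg]Br | starting material
8 | (1R,4S,5S)-4-ethenyl-4,6,6-trimethylbicyclo[3.1.1]heptan-2-one | C1C(=O)[C@@H]2C[C@@H](C2(C)C)[C@]1(C)C=C | intermediate
9 | lithium enolate of 8 (not isolated) | C1=C(O[Li])[C@@H]2C[C@@H](C2(C)C)[C@]1(C)C=C | intermediate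
10 | C9-alkylated vinyl pinanone (chain and vinyl anti to the bridge) | COC(=O)C[C@@H](C)CC[C@@H]1C(=O)[C@@H]2C[C@@H](C2(C)C)[C@]1(C)C=C | intermediate
11 | B-alkyl-9-BBN adduct of 10 (not isolated) | COC(=O)C[C@@H](C)CC[C@@H]1C(=O)[C@@H]2C[C@@H](C2(C)C)[C@]1(C)CCB1C2CCCC1CCC2 | intermediate
12 | 2-hydroxyethyl pinanone | COC(=O)C[C@@H](C)CC[C@@H]1C(=O)[C@@H]2C[C@@H](C2(C)C)[C@]1(C)CCO | intermediate
13 | 2-oxoethyl pinanone (aldehyde) | COC(=O)C[C@@H](C)CC[C@@H]1C(=O)[C@@H]2C[C@@H](C2(C)C)[C@]1(C)CC=O | intermediate
14 | prop-2-ynyl pinanone | COC(=O)C[C@@H](C)CC[C@@H]1C(=O)[C@@H]2C[C@@H](C2(C)C)[C@]1(C)CC#C | intermediate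
15 | (Z)-3-(dimethylphenylsilyl)prop-2-enyl pinanone (key-step precursor) | COC(=O)C[C@@H](C)CC[C@@H]1C(=O)[C@@H]2C[C@@H](C2(C)C)[C@]1(C)C/C=C\[Si](C)(C)c1ccccc1 | intermediate
16 | cyclised trichlorotin C7–C8 enolate, 9β-H (not isolated) | COC(=O)C[C@@H](C)CC[C@@H]1C(O[Sn](Cl)(Cl)Cl)=CC[C@H]2C(C)(C)C=CC[C@]12C | intermediate
17 | methyl (13S)-8-oxo-17-nor-9-epi-labd-2-en-15-oate (not isolated) | COC(=O)C[C@@H](C)CC[C@@H]1C(=O)CC[C@H]2C(C)(C)C=CC[C@]12C | intermediate
18 | methyl (13S)-8-oxo-17-norlabd-2-en-15-oate (key-step product) | COC(=O)C[C@@H](C)CC[C@H]1C(=O)CC[C@H]2C(C)(C)C=CC[C@]12C | intermediate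
19 | methyl (13S)-2α,3α-dihydroxy-8-oxo-17-norlabdan-15-oate | COC(=O)C[C@@H](C)CC[C@H]1C(=O)CC[C@H]2C(C)(C)[C@H](O)[C@H](O)C[C@]12C | intermediate
20 | 2α,3α-acetonide of 19 | COC(=O)C[C@@H](C)CC[C@H]1C(=O)CC[C@H]2C(C)(C)[C@@H]3OC(C)(C)O[C@@H]3C[C@]12C | intermediate
21 | potassium C7–C8 enolate of 20 (not isolated) | COC(=O)C[C@@H](C)CC[C@H]1C(O[K])=CC[C@H]2C(C)(C)[C@@H]3OC(C)(C)O[C@@H]3C[C@]12C | intermediate
22 | C7–C8 enol triflate | COC(=O)C[C@@H](C)CC[C@H]1C(OS(=O)(=O)C(F)(F)F)=CC[C@H]2C(C)(C)[C@@H]3OC(C)(C)O[C@@H]3C[C@]12C | intermediate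
23 | methyl (13S)-2α,3α-(isopropylidenedioxy)labd-7-en-15-oate | COC(=O)C[C@@H](C)CC[C@H]1C(C)=CC[C@H]2C(C)(C)[C@@H]3OC(C)(C)O[C@@H]3C[C@]12C | intermediate
24 | methyl (13S)-2α,3α-dihydroxylabd-7-en-15-oate | COC(=O)C[C@@H](C)CC[C@H]1C(C)=CC[C@H]2C(C)(C)[C@H](O)[C@H](O)C[C@]12C | target

**Step count**
Total: 14 steps. Longest linear sequence: 13 steps, running from half-ester 1 through iodide 5 to the target (steps 1, 2 and 4 to 14). The verbenone arm needs only step 3 before the two arms join in step 4.

**Steps most likely to fail**

Step 9 (bears the new-method label). The cyclobutane may not ionise under conditions mild enough for the vinylsilane. The C4 cation may lose a proton or take a hydride from C5 before it is captured, which would also erode the ring-fusion configuration. The vinylsilane may be protodesilylated by adventitious HCl. The fallback uncouples the two events with known reaction types; it sets out from alkyne 14 and returns at 18. Iodotrimethylsilane in CH2Cl2 at −20 °C cleaves the cyclobutane with iodide capture, as established for pinane ketones, and should give the silyl enol ether iodide F1, which aqueous work-up converts into the keto iodide F2 (used without chromatography). Hydrosilylation as in step 8 then gives the Z-vinylsilane keto iodide F3. AgOTf with 2,6-di-tert-butylpyridine in CH2Cl2 at −78 °C ionises the tertiary iodide under non-protic conditions for a vinylsilane-terminated cation cyclisation to 17, and NaOMe/MeOH as in step 9 equilibrates C9 to give 18.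

Step 8. Z/E or β/α selectivity may erode, for example through coordination of ruthenium to the C8 carbonyl, or carbonyl hydrosilylation may compete. The fallback sets out from aldehyde 13 and returns at 18. Stork–Zhao olefination (Ph3P+CH2I I−, NaN(SiMe3)2, THF/HMPA, −78 °C) should give the Z-vinyl iodide F4. Stereoretentive palladium-catalysed silylation with Me3SiSiMe3 and (Me2N)3S+ Me3SiF2− ([Pd(allyl)Cl]2 cat.) should then give the Z-trimethylsilyl vinylsilane F5, which is submitted to the conditions of step 9 and converges on 18 with loss of the trimethylsilyl group.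

Step 4. C-alkylation at an enolate carbon next to a quaternary centre may be slow, so that O-alkylation, E2 loss of HI from the iodide or attack of the enolate on its ester takes over.

**Further compounds**
F1 | step 9 | ring-opened trimethylsilyl enol ether tertiary iodide (alkyne arm) | COC(=O)C[C@@H](C)CC[C@@H]1C(O[Si](C)(C)C)=CC[C@@H](C(C)(C)I)[C@]1(C)CC#C
F2 | step 9 | ring-opened keto tertiary iodide (alkyne arm) | COC(=O)C[C@@H](C)CC[C@@H]1C(=O)CC[C@@H](C(C)(C)I)[C@]1(C)CC#C
F3 | step 9 | ring-opened keto tertiary iodide with Z-(dimethylphenylsilyl)vinyl arm | COC(=O)C[C@@H](C)CC[C@@H]1C(=O)CC[C@@H](C(C)(C)I)[C@]1(C)C/C=C\[Si](C)(C)c1ccccc1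
F4 | step 8 | pinanone with (Z)-3-iodoprop-2-enyl arm | COC(=O)C[C@@H](C)CC[C@@H]1C(=O)[C@@H]2C[C@@H](C2(C)C)[C@]1(C)C/C=C\I
F5 | step 8 | pinanone with (Z)-3-(trimethylsilyl)prop-2-enyl arm | COC(=O)C[C@@H](C)CC[C@@H]1C(=O)[C@@H]2C[C@@H](C2(C)C)[C@]1(C)C/C=C\[Si](C)(C)C
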